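**Assumption:** the target has no stereocentres (its only stereo-element is the ring-locked cis chromene C=C), so it is achiral and no enantiocontrol is needed.

## Retrosynthetic overview

1. Target 12 ⇐ desilylation of 11 ⇐ key step from enol 10: oxidative dearomatisation of a 6-chromanol to an acyl-p-quinone. This opens the dimethylchroman to the 3-hydroxy-3-methylbutyl chain and lets the enol oxygen add to the quinone C–H next to the acyl group, closing the pyranone (C ring) last.
2. 10 ⇐ C-formylation of deoxybenzoin 9 ⇐ Pd α-arylation of methyl ketone 4 with aryl bromide 8 (makes C3–C1').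
3. 4 ⇐ hydroquinone: mono-acetylation (symmetry broken), then chroman annulation with 2-methylbut-3-en-2-ol. The chroman masks both the side chain and the future 5-OH.
4. 8 ⇐ 4-bromoresorcinol + prenal (B-ring chromene), then TIPS protection.
5. Ring order: B-ring 2H-chromene and the sacrificial A-ring chroman first; the pyranone is formed in the dearomatisation step.

## Route

**Step 1**
Reactants: 1, hydroquinone
Product: 2, 2',5'-dihydroxyacetophenone
Conditions: AcOH, BF3·OEt2, 110 °C
Reagents that add atoms: acetic acid, CC(=O)O
Why: Nencki/Friedel–Crafts C-acylation (O-acylation then Fries under BF3) stops at the chelated mono-ketone because the first acyl group deactivates the ring; this desymmetrises the feedstock.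

**Step 2**
Reactants: 2, 2',5'-dihydroxyacetophenone; 3, 2-methylbut-3-en-2-ol
Product: 4, 1-(6-hydroxy-2,2-dimethylchroman-8-yl)ethan-1-one
Conditions: 3 (1.1 equiv), BF3·OEt2, 1,4-dioxane, rt → 60 °C
Reagents that add atoms: none besides reactant 3 (its five carbons are kept; its OH leaves as water, the ring oxygen is the 2'-O of 2)
Why: Friedel–Crafts prenylation by the dimethylallyl cation then acid-catalysed Markovnikov hydroalkoxylation (tocopherol-type chroman annulation); C3' is the only position ortho to an OH that is not ortho/para to the deactivating acetyl, and only the 2'-OH can close onto it, so the acetyl ends at C8 and the free OH at C6 (no stereocentre).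

**Step 3**
Reactants: 5, 4-bromoresorcinol; 6, 3-methylbut-2-enal (prenal)
Product: 7, 6-bromo-2,2-dimethyl-2H-chromen-7-ol
Conditions: 6 (1.5 equiv), ethylenediammonium diacetate (20 mol %), xylene, reflux, Dean–Stark
Reagents that add atoms: none besides reactant 6 (five carbons kept; its oxygen leaves as water)
Why: Knoevenagel-type C-alkylation at the less hindered C6 of the resorcinol, dehydration to an o-quinone methide and oxa-6π electrocyclisation give the linear 2H-chromene; bromine marks the future C1' (the minor isomer from attack between the two OH groups is removed by chromatography; no stereocentre).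

**Step 4**
Reactants: 7, 6-bromo-2,2-dimethyl-2H-chromen-7-ol
Product: 8, [(6-bromo-2,2-dimethyl-2H-chromen-7-yl)oxy]triisopropylsilane
Conditions: TIPSCl, imidazole, DMF, rt → 40 °C
Reagents that add atoms: triisopropylsilyl chloride, CC(C)[Si](Cl)(C(C)C)C(C)C
Why: standard phenol silylation; the TIPS ether survives LiHMDS and ethoxide, prevents benzofuran formation from the 2'-OH during formylation, and keeps the B ring inert to iodine(III) in the key step.

**Step 5**
Reactants: 4, 1-(6-hydroxy-2,2-dimethylchroman-8-yl)ethan-1-one (1.2 equiv); 8, aryl bromide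
Product: 9, 1-(6-hydroxy-2,2-dimethylchroman-8-yl)-2-{2,2-dimethyl-7-[(triisopropylsilyl)oxy]-2H-chromen-6-yl}ethan-1-one
Conditions: Pd2(dba)3 (2.5 mol %), XPhos (6 mol %), LiHMDS (3.2 equiv), THF, 60 °C
Reagents that add atoms: none
Why: Pd-catalysed ketone α-arylation (Buchwald–Hartwig type) of the methyl-ketone enolate, with the phenol carried as its lithium phenoxide; the bulky ligand and the ortho-OTIPS group stop the reaction at mono-arylation.

**Step 6**
Reactants: 9, deoxybenzoin
Product: 10, (Z)-3-hydroxy-1-(6-hydroxy-2,2-dimethylchroman-8-yl)-2-{2,2-dimethyl-7-[(triisopropylsilyl)oxy]-2H-chromen-6-yl}prop-2-en-1-one (chelated enol of the α-formyl ketone)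
Conditions: NaH (3 equiv), HCO2Et (excess), THF, 0 °C → rt; AcOH quench
Reagents that add atoms: ethyl formate, CCOC=O
Why: crossed Claisen condensation (C-formylation) at the doubly activated benzylic CH2; the product sits as the H-bonded Z-enol and cannot close to a chromone because the ketone aryl has only the chroman ether and a C–H at its ortho positions.

**Step 7 (key step)**
Reactants: 10, enol
Product: 11, 5,8-dihydroxy-6-(3-hydroxy-3-methylbutyl)-3-{2,2-dimethyl-7-[(triisopropylsilyl)oxy]-2H-chromen-6-yl}-4H-chromen-4-one
Conditions: PhI(OAc)2 (2.2 equiv), MeCN/H2O 4:1, 0 °C → rt; then aq. Na2S2O4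
Reagents that add atoms: water, O (becomes the C5–OH oxygen; the enol oxygen becomes O1, the chroman oxygen becomes the tertiary OH)
Why: Proposed new method: the free p-alkoxyphenol is the most oxidisable site (the B-ring phenol is silylated), so iodine(III) gives the aryloxy-oxocarbenium ion, water adds at C8a and the hemiketal collapses as in the tocopherol → tocopherylquinone oxidation, dearomatising the ring to a 2-acyl-1,4-benzoquinone and releasing the chroman oxygen as the tertiary alcohol; the quinone C–H carbon next to the acyl group (β to both carbonyls, the usual site of nucleophilic attack on 2-acylbenzoquinones) is captured 6-endo by the enol oxygen (oxa-Michael, as in chalcone → flavanone closure) and tautomerisation rearomatises to the 5,8-dihydroxychromone; the second equivalent of oxidant holds everything at the quinone level so no acyl-hydroquinone can cyclise onto the wrong oxygen, and dithionite then returns the hydroquinone; closest known reactions are the oxidative ring-opening of 6-chromanols to hydroxyalkyl quinones and conjugate additions at C3 of 2-acylquinones; no stereocentre is formed.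

**Step 8**
Reactants: 11, TIPS-protected isoflavone
Product: 12, 5,8-dihydroxy-6-(3-hydroxy-3-methylbutyl)-3-(7-hydroxy-2,2-dimethyl-2H-chromen-6-yl)-4H-chromen-4-one
Conditions: TBAF/AcOH (1:1), THF, 0 °C, Ar; aq. Na2S2O4 wash
Reagents that add atoms: none
Why: fluoride-mediated Si–O cleavage of the aryl silyl ether; buffering and exclusion of air protect the hydroquinone, and the chromene and tertiary alcohol (both acid-sensitive) are not exposed to acid.

## Compound list

1 | hydroquinone | Oc1ccc(O)cc1 | starting material
2 | 2',5'-dihydroxyacetophenone | CC(=O)c1cc(O)ccc1O | intermediate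
3 | 2-methylbut-3-en-2-ol | CC(C)(O)C=C | starting material
4 | 1-(6-hydroxy-2,2-dimethylchroman-8-yl)ethan-1-one | CC(=O)c1cc(O)cc2c1OC(C)(C)CC2 | intermediate
5 | 4-bromoresorcinol | Oc1ccc(Br)c(O)c1 | starting material
6 | 3-methylbut-2-enal (prenal) | CC(C)=CC=O | starting material
7 | 6-bromo-2,2-dimethyl-2H-chromen-7-ol | CC1(C)C=Cc2cc(Br)c(O)cc2O1 | intermediate
8 | [(6-bromo-2,2-dimethyl-2H-chromen-7-yl)oxy]triisopropylsilane | CC1(C)C=Cc2cc(Br)c(O[Si](C(C)C)(C(C)C)C(C)C)cc2O1 | intermediate
9 | 1-(6-hydroxy-2,2-dimethylchroman-8-yl)-2-{2,2-dimethyl-7-[(triisopropylsilyl)oxy]-2H-chromen-6-yl}ethan-1-one | CC1(C)CCc2cc(O)cc(C(=O)Cc3cc4C=CC(C)(C)Oc4cc3O[Si](C(C)C)(C(C)C)C(C)C)c2O1 | intermediate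
10 | (Z)-3-hydroxy-1-(6-hydroxy-2,2-dimethylchroman-8-yl)-2-{2,2-dimethyl-7-[(triisopropylsilyl)oxy]-2H-chromen-6-yl}prop-2-en-1-one | CC1(C)CCc2cc(O)cc(C(=O)/C(=C\O)c3cc4C=CC(C)(C)Oc4cc3O[Si](C(C)C)(C(C)C)C(C)C)c2O1 | intermediate
11 | 5,8-dihydroxy-6-(3-hydroxy-3-methylbutyl)-3-{2,2-dimethyl-7-[(triisopropylsilyl)oxy]-2H-chromen-6-yl}-4H-chromen-4-one | CC(C)(O)CCc1cc(O)c2occ(-c3cc4C=CC(C)(C)Oc4cc3O[Si](C(C)C)(C(C)C)C(C)C)c(=O)c2c1O | intermediate
12 | 5,8-dihydroxy-6-(3-hydroxy-3-methylbutyl)-3-(7-hydroxy-2,2-dimethyl-2H-chromen-6-yl)-4H-chromen-4-one | CC(C)(O)CCc1cc(O)c2occ(-c3cc4c(cc3O)OC(C)(C)C=C4)c(=O)c2c1O | target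

## Summary

Total steps: 8. Longest linear sequence: 6 (steps 1, 2, 5, 6, 7, 8 from hydroquinone; the bromide arm, steps 3, 4, then 5–8, is also 6).

Three steps most likely to fail, each with a fallback that changes the approach:

1. **Step 7 (oxidative dearomatisation / ring-opening / oxa-Michael cascade).** Risks are comproportionation leading to closure onto the wrong oxygen (the 6-hydroxy-8-alkyl isomer), iodine(III) attack on the enol or chromene, and addition of the tertiary alcohol to the quinone. Fallback: separate the events. Oxidise ketone 4 itself to 2-acetyl-6-(3-hydroxy-3-methylbutyl)-1,4-benzoquinone, install the extra oxygen intermolecularly by Thiele–Winter-type addition next to the acetyl group, and then build the isoflavone from the resulting 2,3,6-trioxygenated acetophenone by conventional arylation, formylation and cyclodehydration.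

2. **Step 5 (α-arylation with a free phenoxide on the ketone and a hindered, electron-rich aryl bromide).** Fallback: make the C3–C1' bond after the heterocycle. Formylate 4 and run the step-7 cascade without a B ring to get the 3-unsubstituted 5,8-dihydroxychromone, protect it, iodinate C3, and attach the B ring by Suzuki coupling with the pinacol boronate made from 8.

3. **Step 2 (regiochemistry of the chroman annulation, C3' versus C4'/C6').** Fallback: reverse the order on hydroquinone. Annulate hydroquinone with 3 first to give 2,2-dimethylchroman-6-ol (no regiochemical question, by symmetry), O-acetylate so the ring ether oxygen becomes the dominant director, Friedel–Crafts acetylate at C8, and deacetylate to 4.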